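**Retrosynthetic overview**

1. Target 11 ⇐ tri-O-benzyl ether 10 by global hydrogenolysis.
2. 10 ⇐ open-chain chalcone/1,3-diketone 8. Both pyranone rings close last, in one flask: the (2S)-flavanone C-ring first (catalytic asymmetric oxa-Michael), then the flavone C-ring (cyclodehydration).
3. 8 ⇐ chalcone acid 5 + acetophenone 6 (Claisen-type C-acylation, flavone-side A-ring attached).
4. 5 ⇐ aldehyde-ester 3 + acetophenone 4 (Claisen–Schmidt with concurrent saponification, flavanone-side A-ring attached).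
5. 3 ⇐ phenol 1 + aryl fluoride 2 (SNAr diaryl ether); all four benzene rings are purchased.

Assumption: the quinidine-derived thiourea is taken to give the (2S)-flavanone; the sense is checked by CD on 10 and the quinine-derived pseudoenantiomer is used instead if it is opposite.

**Route**

Step 1
Reactants: 1 4-(benzyloxy)-3-hydroxybenzaldehyde; 2 ethyl 4-fluorobenzoate
Product: 3 ethyl 4-[2-(benzyloxy)-5-formylphenoxy]benzoate
Conditions: Cs2CO3 (1.5 equiv), DMSO, 120 °C, 16 h, N2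
Reagents that add atoms: none
Why: SNAr diaryl-ether formation, in which the 3-phenoxide of 1 (meta to CHO, so still nucleophilic) displaces fluoride para to the ester of 2 through a Meisenheimer adduct, and neither partner is enolisable.

Step 2
Reactants: 3 ethyl 4-[2-(benzyloxy)-5-formylphenoxy]benzoate; 4 1-(2,6-dihydroxy-4-methoxyphenyl)ethanone
Product: 5 4-{2-(benzyloxy)-5-[(1E)-3-(2,6-dihydroxy-4-methoxyphenyl)-3-oxoprop-1-en-1-yl]phenoxy}benzoic acid
Conditions: KOH (50% aq, 15 equiv), EtOH, 0 °C → rt, 48 h, Ar; then ice-cold 2 M HCl to pH 2, rapid filtration/extraction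
Reagents that add atoms: potassium hydroxide, [K+].[OH-] (its oxygen becomes the carboxylic acid OH)
Why: Claisen–Schmidt condensation (aldol addition then E1cB dehydration gives the E-enone) with concurrent ester saponification; in strong alkali the 2',6'-dihydroxychalcone stays ring-open as its phenolate, and fast cold acidification delivers it uncyclised.

Step 3
Reactants: 5 4-{2-(benzyloxy)-5-[(1E)-3-(2,6-dihydroxy-4-methoxyphenyl)-3-oxoprop-1-en-1-yl]phenoxy}benzoic acid; 6 1-[2,4-bis(benzyloxy)-6-hydroxyphenyl]ethanone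
Product: 8 1-[2,4-bis(benzyloxy)-6-hydroxyphenyl]-3-(4-{2-(benzyloxy)-5-[(1E)-3-(2,6-dihydroxy-4-methoxyphenyl)-3-oxoprop-1-en-1-yl]phenoxy}phenyl)propane-1,3-dione, via acyl imidazolide 7 (not isolated)
Conditions: (i) 5, CDI (1.1 equiv), THF, 0 °C → rt, 1 h; (ii) 6 (1.5 equiv), LiHMDS (8 equiv), THF, −78 °C, 1 h, then add solution (i), −78 → 0 °C, 3 h; cold 1 M HCl
Reagents that add atoms: none
Why: Crossed Claisen C-acylation (a one-step equivalent of the Baker–Venkataraman transposition) of the phenoxide–enolate dianion of 6 by the acyl imidazolide, while excess base holds the chalcone as an unreactive bis-phenoxide so the enolate attacks the acyl group and not the enone.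

Step 4
Reactants: 8 1-[2,4-bis(benzyloxy)-6-hydroxyphenyl]-3-(4-{2-(benzyloxy)-5-[(1E)-3-(2,6-dihydroxy-4-methoxyphenyl)-3-oxoprop-1-en-1-yl]phenoxy}phenyl)propane-1,3-dione
Product: 10 (2S)-2-(4-(benzyloxy)-3-{4-[5,7-bis(benzyloxy)-4-oxo-4H-chromen-2-yl]phenoxy}phenyl)-5-hydroxy-7-methoxy-2,3-dihydro-4H-chromen-4-one, via flavanone diketone 9 (not isolated)
Conditions: N-[3,5-bis(trifluoromethyl)phenyl]-N'-[(9R)-6'-methoxycinchonan-9-yl]thiourea (quinidine-derived, 20 mol%), toluene/CH2Cl2 2:1 (0.02 M), −20 °C, 72 h; then p-TsOH·H2O (0.5 equiv), 40 °C, 3 h, same flask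
Reagents that add atoms: none
Why: Proposed new method: the bifunctional cinchona thiourea should bind the chalcone carbonyl through its thiourea N–H bonds while the quinuclidine activates a 2'/6'-OH (either gives the same product), so the phenol adds 6-endo-trig to one enantioface of the E-enone and sets C2 as (S), the new 5-OH···O=C chelate making closure irreversible, after which TsOH in the same flask cyclodehydrates the o-hydroxyaryl 1,3-diketone (hemiketalisation, loss of water) to the flavone without touching the acid-stable C2 centre; the closest known reaction types are the thiourea-catalysed asymmetric intramolecular oxa-Michael (biomimetic chalcone-to-flavanone) cyclisation and the acid-mediated final stage of the Baker–Venkataraman flavone synthesis, here run as one tandem double cyclisation at high dilution to suppress intermolecular diketone-to-enone Michael addition.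

Step 5
Reactants: 10 (2S)-2-(4-(benzyloxy)-3-{4-[5,7-bis(benzyloxy)-4-oxo-4H-chromen-2-yl]phenoxy}phenyl)-5-hydroxy-7-methoxy-2,3-dihydro-4H-chromen-4-one
Product: 11 (2S)-2-{3-[4-(5,7-dihydroxy-4-oxo-4H-chromen-2-yl)phenoxy]-4-hydroxyphenyl}-5-hydroxy-7-methoxy-2,3-dihydro-4H-chromen-4-one
Conditions: H2 (1 atm), 10% Pd/C, EtOAc/MeOH 1:1, rt, 3 h
Reagents that add atoms: none
Why: Catalytic hydrogenolysis of the three aryl benzyl ethers under neutral conditions, where a short run at 1 atm leaves the flavone C2=C3 bond, both ketones and the benzylic C2–O bond intact and does not affect the C2 stereocentre.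

**Compound list**

1 | 4-(benzyloxy)-3-hydroxybenzaldehyde | O=Cc1ccc(OCc2ccccc2)c(O)c1 | starting material
2 | ethyl 4-fluorobenzoate | CCOC(=O)c1ccc(F)cc1 | starting material
3 | ethyl 4-[2-(benzyloxy)-5-formylphenoxy]benzoate | CCOC(=O)c1ccc(Oc2cc(C=O)ccc2OCc2ccccc2)cc1 | intermediate
4 | 1-(2,6-dihydroxy-4-methoxyphenyl)ethanone | CC(=O)c1c(O)cc(OC)cc1O | starting material
5 | 4-{2-(benzyloxy)-5-[(1E)-3-(2,6-dihydroxy-4-methoxyphenyl)-3-oxoprop-1-en-1-yl]phenoxy}benzoic acid | COc1cc(O)c(C(=O)/C=C/c2ccc(OCc3ccccc3)c(Oc3ccc(C(=O)O)cc3)c2)c(O)c1 | intermediate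
6 | 1-[2,4-bis(benzyloxy)-6-hydroxyphenyl]ethanone | CC(=O)c1c(O)cc(OCc2ccccc2)cc1OCc1ccccc1 | starting material
7 | (2E)-3-{4-(benzyloxy)-3-[4-(1H-imidazole-1-carbonyl)phenoxy]phenyl}-1-(2,6-dihydroxy-4-methoxyphenyl)prop-2-en-1-one (acyl imidazolide, not isolated) | COc1cc(O)c(C(=O)/C=C/c2ccc(OCc3ccccc3)c(Oc3ccc(C(=O)n4ccnc4)cc3)c2)c(O)c1 | intermediate
8 | 1-[2,4-bis(benzyloxy)-6-hydroxyphenyl]-3-(4-{2-(benzyloxy)-5-[(1E)-3-(2,6-dihydroxy-4-methoxyphenyl)-3-oxoprop-1-en-1-yl]phenoxy}phenyl)propane-1,3-dione (drawn as diketone; enol and hemiketal tautomers) | COc1cc(O)c(C(=O)/C=C/c2ccc(OCc3ccccc3)c(Oc3ccc(C(=O)CC(=O)c4c(O)cc(OCc5ccccc5)cc4OCc4ccccc4)cc3)c2)c(O)c1 | intermediate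
9 | 1-[2,4-bis(benzyloxy)-6-hydroxyphenyl]-3-(4-{2-(benzyloxy)-5-[(2S)-5-hydroxy-7-methoxy-4-oxo-3,4-dihydro-2H-chromen-2-yl]phenoxy}phenyl)propane-1,3-dione (flavanone diketone, not isolated) | COc1cc(O)c2c(c1)O[C@H](c1ccc(OCc3ccccc3)c(Oc3ccc(C(=O)CC(=O)c4c(O)cc(OCc5ccccc5)cc4OCc4ccccc4)cc3)c1)CC2=O | intermediate
10 | (2S)-2-(4-(benzyloxy)-3-{4-[5,7-bis(benzyloxy)-4-oxo-4H-chromen-2-yl]phenoxy}phenyl)-5-hydroxy-7-methoxy-2,3-dihydro-4H-chromen-4-one | COc1cc(O)c2c(c1)O[C@H](c1ccc(OCc3ccccc3)c(Oc3ccc(-c4cc(=O)c5c(OCc6ccccc6)cc(OCc6ccccc6)cc5o4)cc3)c1)CC2=O | intermediate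
11 | (2S)-2-{3-[4-(5,7-dihydroxy-4-oxo-4H-chromen-2-yl)phenoxy]-4-hydroxyphenyl}-5-hydroxy-7-methoxy-2,3-dihydro-4H-chromen-4-one (CNP0145819.1) | COc1cc(O)c2c(c1)O[C@H](c1ccc(O)c(Oc3ccc(-c4cc(=O)c5c(O)cc(O)cc5o4)cc3)c1)CC2=O | target

**Step count**

Total steps: 5. Longest linear sequence: 5 steps (1/2 → 3 → 5 → 8 → 10 → 11).

**Three steps most likely to fail, with fallbacks**

Step 4 (tandem asymmetric oxa-Michael/cyclodehydration). The risks are modest enantioselectivity for an unactivated chalcone, catalyst sequestration by the acidic diketone enol, and partial racemisation of the p-alkoxybenzylic C2–O bond in the acid stage. The fallback sets out from 8 and returns at 10. Cyclise 8 without a chiral catalyst (NaOAc, EtOH, reflux; then p-TsOH, toluene, 60 °C) to the racemic tri-O-benzyl biflavonoid F1, and resolve it by preparative chiral SFC on an amylose carbamate phase. This gives 10, and the (R)-enantiomer F2 is set aside.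

Step 3 (C-acylation in the presence of the free chalcone). The risks are enolate Michael addition to the enone, O-acylation of phenoxides, and base-induced racemic ring closure of the chalcone. The fallback sets out from 5 (through imidazolide 7) and returns at 8. O-acylate the potassium phenoxide of 6 (3 equiv, excess recovered) with 7 in THF to give the aryl ester 2-acetyl-3,5-bis(benzyloxy)phenyl 4-{2-(benzyloxy)-5-[(1E)-3-(2,6-dihydroxy-4-methoxyphenyl)-3-oxoprop-1-en-1-yl]phenoxy}benzoate F3. Then carry out the intramolecular Baker–Venkataraman acyl transfer (KOH, pyridine, 50 °C; cold acidification) to reach 8.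

Step 2 (Claisen–Schmidt with the unprotected 2,6-dihydroxyacetophenone). The risks are a sluggish polyanion enolate, competing Cannizzaro reaction of 3, and some racemic flavanone on acidification. The fallback sets out from 4 and returns at 5. Protect 4 (MOMCl, NaH, DMF) as 1-[4-methoxy-2,6-bis(methoxymethoxy)phenyl]ethanone F4. Condense F4 with 3 (KOH, EtOH/H2O, rt; ester saponified in the same pot) to give the bis-MOM chalcone acid 4-{2-(benzyloxy)-5-[(1E)-3-[4-methoxy-2,6-bis(methoxymethoxy)phenyl]-3-oxoprop-1-en-1-yl]phenoxy}benzoic acid F5. Remove both MOM groups under cold, brief acid conditions (3 M HCl, MeOH/THF, 0–20 °C) to give 5.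

**Further compounds**

F1 | step 4 | racemic 2-(4-(benzyloxy)-3-{4-[5,7-bis(benzyloxy)-4-oxo-4H-chromen-2-yl]phenoxy}phenyl)-5-hydroxy-7-methoxy-2,3-dihydro-4H-chromen-4-one | COc1cc(O)c2c(c1)OC(c1ccc(OCc3ccccc3)c(Oc3ccc(-c4cc(=O)c5c(OCc6ccccc6)cc(OCc6ccccc6)cc5o4)cc3)c1)CC2=O
F2 | step 4 | (2R)-2-(4-(benzyloxy)-3-{4-[5,7-bis(benzyloxy)-4-oxo-4H-chromen-2-yl]phenoxy}phenyl)-5-hydroxy-7-methoxy-2,3-dihydro-4H-chromen-4-one | COc1cc(O)c2c(c1)O[C@@H](c1ccc(OCc3ccccc3)c(Oc3ccc(-c4cc(=O)c5c(OCc6ccccc6)cc(OCc6ccccc6)cc5o4)cc3)c1)CC2=O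
F3 | step 3 | 2-acetyl-3,5-bis(benzyloxy)phenyl 4-{2-(benzyloxy)-5-[(1E)-3-(2,6-dihydroxy-4-methoxyphenyl)-3-oxoprop-1-en-1-yl]phenoxy}benzoate | COc1cc(O)c(C(=O)/C=C/c2ccc(OCc3ccccc3)c(Oc3ccc(C(=O)Oc4cc(OCc5ccccc5)cc(OCc5ccccc5)c4C(C)=O)cc3)c2)c(O)c1
F4 | step 2 | 1-[4-methoxy-2,6-bis(methoxymethoxy)phenyl]ethanone | CC(=O)c1c(OCOC)cc(OC)cc1OCOC
F5 | step 2 | 4-{2-(benzyloxy)-5-[(1E)-3-[4-methoxy-2,6-bis(methoxymethoxy)phenyl]-3-oxoprop-1-en-1-yl]phenoxy}benzoic acid | COCOc1cc(OC)cc(OCOC)c1C(=O)/C=C/c1ccc(OCc2ccccc2)c(Oc2ccc(C(=O)O)cc2)c1
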